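## Retrosynthetic overview
- Hypholomine B ⇒ two molecules of hispidin. The C3–C3a and O1–C2 bonds of the dihydrofuran are cut together. In the forward direction this is a catalyst-controlled, protecting-group-free oxidative head-to-tail dimerisation (phenoxyl radical coupling, then quinone methide closure). It is the last step and sets both stereocentres.
- Hispidin ⇒ its catechol dimethyl ether (aryl methyl ether cleavage).
- Dimethyl ether ⇒ triacetic acid lactone + veratraldehyde, cut across the styryl C=C (dianion aldol addition, then dehydration).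
- Ring order: both pyranone rings and both arenes are bought intact. The dihydrofuran is the only ring made, and it is made last.

Assumption: the sense of induction of the chiral acid cannot be predicted with certainty. Whichever enantiomer gives (2R,3R) is meant; both are equally available, and the first analytical run (chiral HPLC plus ECD) shows which to use.

## Route

Step 1
Reactants: 1 4-hydroxy-6-methyl-2H-pyran-2-one (triacetic acid lactone); 2 3,4-dimethoxybenzaldehyde (veratraldehyde)
Product: 5 6-[(E)-2-(3,4-dimethoxyphenyl)ethenyl]-4-hydroxy-2H-pyran-2-one, via dilithio dianion 3 (not isolated), via aldol adduct 4 (not isolated)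
Conditions: LiN(iPr)2 (commercial solution, 2.3 equiv), THF, −78 → −20 °C, 1 h; 2 (1.0 equiv), −78 → 0 °C; then 6 M HCl (pH 1), 55 °C, 2 h; filter the yellow solid
Reagents that add atoms: none
Why: The second deprotonation of 1 takes place at the 6-methyl group, so the more reactive carbanion terminus of dianion 3 adds to the aldehyde (vinylogous aldol addition of a dianion), and the electron-rich benzylic alcohol 4 then loses water under acid (E1 dehydration) to the conjugated, thermodynamically preferred E-alkene, so no stereocentre remains.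

Step 2
Reactants: 5 6-[(E)-2-(3,4-dimethoxyphenyl)ethenyl]-4-hydroxy-2H-pyran-2-one
Product: 6 hispidin
Conditions: BBr3 (6 equiv), CH2Cl2, −78 °C → rt, 12 h; then ice–water
Reagents that add atoms: none
Why: BBr3 cleaves aryl methyl ethers by Lewis acid complexation and SN2 attack of bromide on the methyl group (aryl methyl ether cleavage), while the pyranone, its 4-OH (held as a borate until the quench) and the conjugated E-alkene are inert at or below room temperature, and no stereocentre is involved.

Step 3
Reactants: 6 hispidin (two molecules)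
Product: 10 (2R,3R)-hypholomine B, via phenoxyl radical 7 (not isolated), via head-to-tail adduct 8 (not isolated), via para-quinone methide 9 (not isolated)
Conditions: Ag2O (0.5 equiv), 3,3′-bis(2,4,6-triisopropylphenyl)-1,1′-binaphthyl-2,2′-diyl hydrogen phosphate (20 mol %; enantiomer chosen for the (2R,3R) product), acetone–toluene 1:1 (0.01 M), 0 °C, dark, Ar, stop at ca. 60% conversion; Celite; Sephadex LH-20 (MeOH), 6 and the acid recovered
Reagents that add atoms: none
Why: Proposed new method: Ag2O is the classical one-electron oxidant for the biomimetic 8–5′ dimerisation of caffeate and ferulate esters to trans-2-aryl-2,3-dihydrobenzofurans, and here it removes a hydrogen atom from the 4′-OH of 6 to give radical 7, whose spin reaches both the styryl carbon next to the pyranone and pyranone C-3, so two radicals join head-to-tail to adduct 8; this C–C bond links the termini of two highly delocalised radicals and should therefore form reversibly (as in the persistent-radical equilibria of bis(quinone methide) dimers of stilbenoid phenols), and the bulky chiral phosphate, sitting next to the new centre, removes the acidic C-3 proton of one equilibrating stereoisomer faster than of the others, which fixes the future C-3 in 9 (closest known reaction type: chiral-phosphoric-acid-controlled Minisci-type radical addition, with reversible radical addition followed by enantiodetermining phosphate-mediated deprotonation, together with chiral-phosphoric-acid-catalysed additions to para-quinone methides); the pyranone 4-OH then closes on the methide carbon (5-exo-trig oxa-Michael addition) anti to the pyranyl group, and because this benzylic C–O bond can reopen under the acid, C-2 settles in the thermodynamic trans, i.e. (R), configuration; the acidic aprotic medium keeps the pyranone un-ionised, which holds back the competing Michael addition of pyronate to the ring of the ortho-quinone.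

## Compound list
1 | 4-hydroxy-6-methyl-2H-pyran-2-one (triacetic acid lactone) | Cc1cc(O)cc(=O)o1 | starting material
2 | 3,4-dimethoxybenzaldehyde (veratraldehyde) | COc1ccc(C=O)cc1OC | starting material
3 | dilithio dianion of 1 (4-OLi, 6-CH2Li) | [Li]Cc1cc(O[Li])cc(=O)o1 | intermediate
4 | 6-[2-(3,4-dimethoxyphenyl)-2-hydroxyethyl]-4-hydroxy-2H-pyran-2-one, racemic carbinol | COc1ccc(C(O)Cc2cc(O)cc(=O)o2)cc1OC | intermediate
5 | 6-[(E)-2-(3,4-dimethoxyphenyl)ethenyl]-4-hydroxy-2H-pyran-2-one | COc1ccc(/C=C/c2cc(O)cc(=O)o2)cc1OC | intermediate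
6 | hispidin, 6-[(E)-2-(3,4-dihydroxyphenyl)ethenyl]-4-hydroxy-2H-pyran-2-one | O=c1cc(O)cc(/C=C/c2ccc(O)c(O)c2)o1 | intermediate
7 | hispidin 4′-phenoxyl (semiquinone) radical | [O]c1ccc(/C=C/c2cc(O)cc(=O)o2)cc1O | intermediate
8 | head-to-tail adduct of two radicals 7: the carbon next to the pyranone of one unit is bonded to C-3 of the other, and both catechols are present as 2-hydroxy-para-quinone methides; the CH(pyranyl) centre is (S), the same spatial arrangement as C-3 of 10; the transient sp3 C-3 and the methide geometries are undefined | O=c1cc(O)cc([C@@H](C=C2C=CC(=O)C(O)=C2)C2C(O)=CC(=CC=C3C=CC(=O)C(O)=C3)OC2=O)o1 | intermediate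
9 | 3-[(1S)-1-(4-hydroxy-2-oxo-2H-pyran-6-yl)-2-(3-hydroxy-4-oxocyclohexa-2,5-dien-1-ylidene)ethyl]hispidin (para-quinone methide; the (S) descriptor corresponds to (3R) in 10 because the priorities change; methide geometry undefined) | O=c1cc(O)cc([C@@H](C=C2C=CC(=O)C(O)=C2)c2c(O)cc(/C=C/c3ccc(O)c(O)c3)oc2=O)o1 | intermediate
10 | (2R,3R)-2-(3,4-dihydroxyphenyl)-6-[(E)-2-(3,4-dihydroxyphenyl)ethenyl]-3-(4-hydroxy-2-oxo-2H-pyran-6-yl)-2,3-dihydro-4H-furo[3,2-c]pyran-4-one (trans; hypholomine B) | O=c1cc(O)cc([C@@H]2c3c(cc(/C=C/c4ccc(O)c(O)c4)oc3=O)O[C@H]2c2ccc(O)c(O)c2)o1 | target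

Total step count: 3. Longest linear sequence: 3 (1 or 2 → 5 → 6 → 10).

## Steps most likely to fail

**Step 3 (highest risk).**
- The pyranone may attack the aryl ring of the ortho-quinone instead of the styryl carbon.
- The product catechols may be over-oxidised.
- Uncatalysed tautomerisation or ring closure of 8 would erode the ee.

The fallback sets out from 5 and comes back at 10. With the catechols still masked, no ortho-quinone can form.
- Compound 5 is dimerised with Mn(OAc)3·2H2O (trivalent manganese, one equivalent per 5) in AcOH at 60 °C.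
- The oxidant now generates the C-3 radical of the 4-hydroxypyranone, as in oxidative 1,3-dicarbonyl/alkene [3+2] annulations. This radical adds to the styryl carbon next to the pyranone of a second molecule.
- The benzylic radical is oxidised to the cation and closed by the 4-oxygen.
- The result is the racemic trans product, a 1:1 mixture of (2R,3R)-tetra-O-methylhypholomine B F1 and (2S,3S)-tetra-O-methylhypholomine B F2.
- The two are separated by preparative SFC on an amylose carbamate phase.
- F1 is demethylated with BBr3 (CH2Cl2, −78 → 0 °C) to 10. Any reversible opening of the C2–O bond recloses to the trans ring without touching C-3.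

**Step 1.** Dianion 3 is poorly soluble. The benzylic cation from 4 can alkylate C-3 of another pyranone instead of eliminating.

The fallback sets out from 2 and comes back at 5. It builds the pyranone ring instead of buying it.
- Doebner–Knoevenagel condensation of 2 with malonic acid (pyridine, cat. piperidine, 90 °C) gives (E)-3,4-dimethoxycinnamic acid F3.
- 1,1′-Carbonyldiimidazole (THF, rt) converts it into (E)-3,4-dimethoxycinnamoyl imidazolide F4.
- F4 C-acylates the lithium dienolate of 2,2,6-trimethyl-4H-1,3-dioxin-4-one F5 (made with LiN(SiMe3)2, THF, −78 °C, two equivalents). The product is 6-[(E)-4-(3,4-dimethoxyphenyl)-2-oxobut-3-enyl]-2,2-dimethyl-4H-1,3-dioxin-4-one F6.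
- Heating in toluene at 110 °C expels acetone. The resulting (E)-7-(3,4-dimethoxyphenyl)-3,5-dioxohepta-1,6-dien-1-one (acylketene) F7 closes through its enol oxygen, the triketide lactonisation of the polyketide pathway, to give 5.

**Step 2.** Compound 5 is poorly soluble in CH2Cl2. HBr from BBr3 may add to or polymerise the electron-rich styrene, and hispidin is awkward to free from boron residues.

The fallback sets out from dianion 3 (made from 1 as in step 1) and comes back at 6. It uses fluoride-labile groups, so no Lewis acid is needed.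
- 3,4-Dihydroxybenzaldehyde is silylated (TBSCl, imidazole, DMF) to 3,4-bis(tert-butyldimethylsilyloxy)benzaldehyde F8.
- F8 replaces 2 in the addition to 3 and gives 6-{2-[3,4-bis(tert-butyldimethylsilyloxy)phenyl]-2-hydroxyethyl}-4-hydroxy-2H-pyran-2-one F9.
- Catalytic TsOH in toluene at 80 °C dehydrates F9 to 3′,4′-bis-O-(tert-butyldimethylsilyl)hispidin F10.
- KHF2 in MeOH at rt frees the two phenols to give 6.

Further compounds
F1 | step 3 | (2R,3R)-2-(3,4-dimethoxyphenyl)-6-[(E)-2-(3,4-dimethoxyphenyl)ethenyl]-3-(4-hydroxy-2-oxo-2H-pyran-6-yl)-2,3-dihydro-4H-furo[3,2-c]pyran-4-one | O=c1cc(O)cc([C@@H]2c3c(cc(/C=C/c4ccc(OC)c(OC)c4)oc3=O)O[C@H]2c2ccc(OC)c(OC)c2)o1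
F2 | step 3 | (2S,3S) enantiomer of F1 | O=c1cc(O)cc([C@H]2c3c(cc(/C=C/c4ccc(OC)c(OC)c4)oc3=O)O[C@@H]2c2ccc(OC)c(OC)c2)o1
F3 | step 1 | (E)-3,4-dimethoxycinnamic acid | COc1ccc(/C=C/C(=O)O)cc1OC
F4 | step 1 | (E)-3-(3,4-dimethoxyphenyl)-1-(1H-imidazol-1-yl)prop-2-en-1-one | COc1ccc(/C=C/C(=O)n2ccnc2)cc1OC
F5 | step 1 | lithium dienolate of 2,2,6-trimethyl-4H-1,3-dioxin-4-one | C=C1C=C(O[Li])OC(C)(C)O1
F6 | step 1 | 6-[(E)-4-(3,4-dimethoxyphenyl)-2-oxobut-3-enyl]-2,2-dimethyl-4H-1,3-dioxin-4-one | COc1ccc(/C=C/C(=O)CC2=CC(=O)OC(C)(C)O2)cc1OC
F7 | step 1 | (E)-7-(3,4-dimethoxyphenyl)-3,5-dioxohepta-1,6-dien-1-one (acylketene) | COc1ccc(/C=C/C(=O)CC(=O)C=C=O)cc1OC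
F8 | step 2 | 3,4-bis(tert-butyldimethylsilyloxy)benzaldehyde | O=Cc1ccc(O[Si](C)(C)C(C)(C)C)c(O[Si](C)(C)C(C)(C)C)c1
F9 | step 2 | 6-{2-[3,4-bis(tert-butyldimethylsilyloxy)phenyl]-2-hydroxyethyl}-4-hydroxy-2H-pyran-2-one, racemic | OC(Cc1cc(O)cc(=O)o1)c1ccc(O[Si](C)(C)C(C)(C)C)c(O[Si](C)(C)C(C)(C)C)c1
F10 | step 2 | 6-{(E)-2-[3,4-bis(tert-butyldimethylsilyloxy)phenyl]ethenyl}-4-hydroxy-2H-pyran-2-one | O=c1cc(O)cc(/C=C/c2ccc(O[Si](C)(C)C(C)(C)C)c(O[Si](C)(C)C(C)(C)C)c2)o1
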